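**Strategy.** Atom numbers follow the abietane skeleton: ring A (saturated) holds C4 with its CH3 and CO2H, ring B (cyclohexene) holds C8 with CO2H and C9 with the keto chain; C5 and C10 are the fusion carbons. Ring A is cut in a retro-Diels–Alder sense through the fusion bond C5–C10 and through C3–C4. One intramolecular Diels–Alder reaction of a linear triene then forms both bonds, closes ring A as the new cyclohexene and ring B around the C6–C9 tether, and sets C4, C5 and C10 from the C8/C9 pair. It exploits the hidden (E)-2-methyl-2-enoate C4=C5 and the methyl-bearing diene terminus C10. The triene comes from an Ireland–Claisen rearrangement.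

Key step: step 10

Remark on the chemistry: the (S,S) ligand in step 4 is assumed to deliver the R carbinol; if the sense proves opposite, the (R,R) ligand is used.

**Step 1**
Reactants: 1 2-methylpropanenitrile; 2 but-3-en-1-ylmagnesium bromide
Product: 3 2-methylhept-6-en-3-one
Conditions: THF, 0 °C to reflux; then 2 M HCl, rt
Reagents that add atoms: water (O)
Why: Grignard addition to a nitrile stops at the magnesium ketimine, which aqueous acid hydrolyses to the isopropyl ketone of the side chain without over-addition.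

**Step 2**
Reactants: 3 2-methylhept-6-en-3-one
Product: 4 2-(but-3-en-1-yl)-2-(propan-2-yl)-1,3-dioxolane
Conditions: HOCH2CH2OH, TsOH·H2O (cat.), benzene, reflux, Dean–Stark trap
Reagents that add atoms: ethane-1,2-diol (OCCO)
Why: acid-catalysed ketalisation with azeotropic removal of water masks the enolisable ketone for the later amide-base steps.

**Step 3**
Reactants: 4 2-(but-3-en-1-yl)-2-(propan-2-yl)-1,3-dioxolane; 5 2-methylprop-2-enal
Product: 6 (2E)-2-methyl-5-[2-(propan-2-yl)-1,3-dioxolan-2-yl]pent-2-enal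
Conditions: second-generation Grubbs catalyst (H2IMes)(PCy3)Cl2Ru=CHPh (5 mol %), 5 (5 equiv), CH2Cl2, 40 °C
Reagents that add atoms: none
Why: olefin cross-metathesis of a terminal alkene with an excess of the 1,1-disubstituted enal should give the trisubstituted enal as the E isomer under thermodynamic control.

**Step 4**
Reactants: 6 (2E)-2-methyl-5-[2-(propan-2-yl)-1,3-dioxolan-2-yl]pent-2-enal; 7 ethynyl(trimethyl)silane
Product: 8 (3R,4E)-4-methyl-7-[2-(propan-2-yl)-1,3-dioxolan-2-yl]-1-(trimethylsilyl)hept-4-en-1-yn-3-ol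
Conditions: Me2Zn (3 equiv), (S,S)-ProPhenol (20 mol %), Ph3P=O (40 mol %), toluene, 4 °C; then aq. NH4Cl
Reagents that add atoms: none
Why: catalytic asymmetric alkynylation of an aldehyde, in which the zinc acetylide held by the dinuclear zinc–ProPhenol complex adds to one face of the enal, sets the R carbinol centre that is later relayed to C9.

**Step 5**
Reactants: 9 hex-5-enoic acid; 10 benzyl 2-methylprop-2-enoate
Product: 11 (5E)-7-(benzyloxy)-6-methyl-7-oxohept-5-enoic acid
Conditions: second-generation Grubbs catalyst (H2IMes)(PCy3)Cl2Ru=CHPh (5 mol %), 10 (4 equiv), CH2Cl2, 40 °C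
Reagents that add atoms: none
Why: olefin cross-metathesis of a terminal alkene with a methacrylate is selective for the (E)-2-methyl-2-enoate and tolerates the free acid, so the dienophile arm is made in one step.

**Step 6**
Reactants: 8 (3R,4E)-4-methyl-7-[2-(propan-2-yl)-1,3-dioxolan-2-yl]-1-(trimethylsilyl)hept-4-en-1-yn-3-ol; 11 (5E)-7-(benzyloxy)-6-methyl-7-oxohept-5-enoic acid
Product: 12 1-benzyl 7-[(3R,4E)-4-methyl-7-[2-(propan-2-yl)-1,3-dioxolan-2-yl]-1-(trimethylsilyl)hept-4-en-1-yn-3-yl] (2E)-2-methylhept-2-enedioate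
Conditions: DCC (1.2 equiv), DMAP (0.1 equiv), CH2Cl2, 0 °C to rt
Reagents that add atoms: none
Why: Steglich esterification acylates the secondary carbinol under neutral conditions without breaking its C–O bond, so the R configuration is kept.

**Step 7**
Reactants: 12 1-benzyl 7-[(3R,4E)-4-methyl-7-[2-(propan-2-yl)-1,3-dioxolan-2-yl]-1-(trimethylsilyl)hept-4-en-1-yn-3-yl] (2E)-2-methylhept-2-enedioate
Product: 16 1-benzyl 7-methyl (2E,6R)-2-methyl-6-[(3E,5S)-4-methyl-7-[2-(propan-2-yl)-1,3-dioxolan-2-yl]-1-(trimethylsilyl)hept-3-en-1-yn-5-yl]hept-2-enedioate, via silyl ketene acetal 13 (not isolated), via trimethylsilyl ester 14 (not isolated), via carboxylic acid 15 (not isolated)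
Conditions: LiN(iPr)2 (1.15 equiv), Me3SiCl (1.5 equiv), THF, −78 °C to 45 °C; 1 M HCl; then Me3SiCHN2, toluene/MeOH, 0 °C
Reagents that add atoms: (trimethylsilyl)diazomethane (C[Si](C)(C)C=[N+]=[N-])
Why: Ireland–Claisen rearrangement, in which kinetic enolisation of the saturated ester in THF gives the (E)-silyl ketene acetal that rearranges through a chair with the alkynyl group equatorial, should transfer the carbinol chirality to C9, place the C8 carboxyl and the C9 chain trans on the future ring B, and give the new C10=C1 olefin E, after which the acid is methylated in the same pot.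

**Step 8**
Reactants: 16 1-benzyl 7-methyl (2E,6R)-2-methyl-6-[(3E,5S)-4-methyl-7-[2-(propan-2-yl)-1,3-dioxolan-2-yl]-1-(trimethylsilyl)hept-3-en-1-yn-5-yl]hept-2-enedioate
Product: 17 1-benzyl 7-methyl (2E,6R)-2-methyl-6-[(3E,5S)-4-methyl-7-[2-(propan-2-yl)-1,3-dioxolan-2-yl]hept-3-en-1-yn-5-yl]hept-2-enedioate
Conditions: Bu4NF (1.1 equiv), AcOH (1.1 equiv), THF, 0 °C
Reagents that add atoms: none
Why: fluoride-mediated protodesilylation of the alkynylsilane, buffered with acetic acid so that both esters survive, frees the terminal alkyne.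

**Step 9**
Reactants: 17 1-benzyl 7-methyl (2E,6R)-2-methyl-6-[(3E,5S)-4-methyl-7-[2-(propan-2-yl)-1,3-dioxolan-2-yl]hept-3-en-1-yn-5-yl]hept-2-enedioate
Product: 18 1-benzyl 7-methyl (2E,6R)-2-methyl-6-[(3E,5S)-4-methyl-7-[2-(propan-2-yl)-1,3-dioxolan-2-yl]hepta-1,3-dien-5-yl]hept-2-enedioate
Conditions: H2 (1 atm), Pd/CaCO3 poisoned with Pb(OAc)2, quinoline, EtOAc, rt
Reagents that add atoms: none
Why: partial hydrogenation of the terminal alkyne over the lead-poisoned palladium catalyst should stop at the alkene and turn the enyne into the (E)-1,3-diene without touching the trisubstituted olefins or the benzyl ester.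

**Step 10**
Reactants: 18 1-benzyl 7-methyl (2E,6R)-2-methyl-6-[(3E,5S)-4-methyl-7-[2-(propan-2-yl)-1,3-dioxolan-2-yl]hepta-1,3-dien-5-yl]hept-2-enedioate
Product: 19 1-benzyl 6-methyl (1R,4aR,5S,6R,8aR)-1,4a-dimethyl-5-{2-[2-(propan-2-yl)-1,3-dioxolan-2-yl]ethyl}-1,2,4a,5,6,7,8,8a-octahydronaphthalene-1,6-dicarboxylate
Conditions: toluene (0.005 M), BHT (0.1 equiv), 180 °C, sealed tube
Reagents that add atoms: none
Why: thermal intramolecular Diels–Alder reaction of a 1,7,9-decatriene (closest known type: cyclisation of deca-2,7,9-trienoates), in which the diene C10(CH3)=C1–C2=C3 and the (E)-2-methyl-2-enoate C4=C5 combine suprafacially and form C5–C10 and C3–C4 in one concerted, asynchronous step. Ring A is closed as the new cyclohexene by the [4+2] event itself, and ring B is closed by the C5–C10 bond as the four-carbon tether C6–C9 folds into a chair. C4 and C5 follow from the E geometry of the dienophile (ester cis to H-5, CH3 cis to C6), and C10 relative to C5 follows from the ester-endo (anti) transition state, which gives the trans ring fusion with the angular methyl axial. The face of the diene is chosen by the tether chair that keeps both the C9 chain and the C8 ester equatorial, so all three new centres are set relative to C9. The step needs endo over exo and this chair over its flipped form; the trans C8/C9 pair from step 7 and the secondary-orbital preference of the ester should secure them, while high dilution and BHT suppress intermolecular addition and polymerisation.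

**Step 11**
Reactants: 19 1-benzyl 6-methyl (1R,4aR,5S,6R,8aR)-1,4a-dimethyl-5-{2-[2-(propan-2-yl)-1,3-dioxolan-2-yl]ethyl}-1,2,4a,5,6,7,8,8a-octahydronaphthalene-1,6-dicarboxylate
Product: 20 (1R,4aR,5S,6R,8aR)-6-(methoxycarbonyl)-1,4a-dimethyl-5-{2-[2-(propan-2-yl)-1,3-dioxolan-2-yl]ethyl}decahydronaphthalene-1-carboxylic acid
Conditions: H2 (1 atm), 10% Pd/C, EtOAc, rt
Reagents that add atoms: none
Why: heterogeneous catalytic hydrogenation saturates the disubstituted ring A olefin and in the same operation hydrogenolyses the benzyl ester to the free C4 acid, with no stereocentre formed.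

**Step 12**
Reactants: 20 (1R,4aR,5S,6R,8aR)-6-(methoxycarbonyl)-1,4a-dimethyl-5-{2-[2-(propan-2-yl)-1,3-dioxolan-2-yl]ethyl}decahydronaphthalene-1-carboxylic acid
Product: 23 (1R,4aS,5R,8aR)-6-(methoxycarbonyl)-1,4a-dimethyl-5-{2-[2-(propan-2-yl)-1,3-dioxolan-2-yl]ethyl}-1,2,3,4,4a,5,8,8a-octahydronaphthalene-1-carboxylic acid, via phenylselanyl ester 21 (not isolated), via selenoxide 22 (not isolated)
Conditions: LiN(iPr)2 (2.4 equiv), THF, −78 to −20 °C; PhSeBr (1.2 equiv), −78 °C; then 30% H2O2, pyridine, CH2Cl2, 0 °C to rt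
Reagents that add atoms: none
Why: selenoxide syn-elimination, in which the C8 ester enolate (the C4 carboxylate has no α-hydrogen) is selenenylated from the equatorial α face and the selenoxide should eliminate toward the less hindered C7 methylene and not the tertiary C9–H, gives the conjugated C7=C8 ester.

**Step 13**
Reactants: 23 (1R,4aS,5R,8aR)-6-(methoxycarbonyl)-1,4a-dimethyl-5-{2-[2-(propan-2-yl)-1,3-dioxolan-2-yl]ethyl}-1,2,3,4,4a,5,8,8a-octahydronaphthalene-1-carboxylic acid
Product: 25 (1R,4aS,5R,8aR)-1,4a-dimethyl-5-(4-methyl-3-oxopentyl)-1,2,3,4,4a,5,8,8a-octahydronaphthalene-1,6-dicarboxylic acid, via ketal diacid 24 (not isolated)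
Conditions: LiOH·H2O (6 equiv), THF/MeOH/H2O, 50 °C; then 2 M HCl to pH 1, rt
Reagents that add atoms: lithium hydroxide ([Li+].[OH-]); water (O)
Why: saponification of the conjugated methyl ester followed by acid hydrolysis of the dioxolane in the same flask reveals both acids and the ketone, and no stereocentre can epimerise because none is α to a carbonyl group.

**Compound list**

1 | 2-methylpropanenitrile | CC(C)C#N | starting material
2 | but-3-en-1-ylmagnesium bromide | C=CCC[Mg]Br | starting material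
3 | 2-methylhept-6-en-3-one | CC(C)C(=O)CCC=C | intermediate
4 | 2-(but-3-en-1-yl)-2-(propan-2-yl)-1,3-dioxolane | CC(C)C1(CCC=C)OCCO1 | intermediate
5 | 2-methylprop-2-enal | CC(=C)C=O | starting material
6 | (2E)-2-methyl-5-[2-(propan-2-yl)-1,3-dioxolan-2-yl]pent-2-enal | CC(C)C1(CC/C=C(\C)C=O)OCCO1 | intermediate
7 | ethynyl(trimethyl)silane | C#C[Si](C)(C)C | starting material
8 | (3R,4E)-4-methyl-7-[2-(propan-2-yl)-1,3-dioxolan-2-yl]-1-(trimethylsilyl)hept-4-en-1-yn-3-ol | C[Si](C)(C)C#C[C@H](O)/C(C)=C/CCC1(OCCO1)C(C)C | intermediate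
9 | hex-5-enoic acid | C=CCCCC(=O)O | starting material
10 | benzyl 2-methylprop-2-enoate | CC(=C)C(=O)OCc1ccccc1 | starting material
11 | (5E)-7-(benzyloxy)-6-methyl-7-oxohept-5-enoic acid | OC(=O)CCC/C=C(\C)C(=O)OCc1ccccc1 | intermediate
12 | 1-benzyl 7-[(3R,4E)-4-methyl-7-[2-(propan-2-yl)-1,3-dioxolan-2-yl]-1-(trimethylsilyl)hept-4-en-1-yn-3-yl] (2E)-2-methylhept-2-enedioate | C[Si](C)(C)C#C[C@H](OC(=O)CCC/C=C(\C)C(=O)OCc1ccccc1)/C(C)=C/CCC2(OCCO2)C(C)C | intermediate
13 | benzyl (2E,6E)-2-methyl-7-{[(3R,4E)-4-methyl-7-[2-(propan-2-yl)-1,3-dioxolan-2-yl]-1-(trimethylsilyl)hept-4-en-1-yn-3-yl]oxy}-7-[(trimethylsilyl)oxy]hepta-2,6-dienoate | C[Si](C)(C)C#C[C@H](O/C(O[Si](C)(C)C)=C\CC/C=C(\C)C(=O)OCc1ccccc1)/C(C)=C/CCC2(OCCO2)C(C)C | intermediate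
14 | 1-benzyl 7-(trimethylsilyl) (2E,6R)-2-methyl-6-[(3E,5S)-4-methyl-7-[2-(propan-2-yl)-1,3-dioxolan-2-yl]-1-(trimethylsilyl)hept-3-en-1-yn-5-yl]hept-2-enedioate | CC(C)C1(OCCO1)CC[C@H](/C(C)=C/C#C[Si](C)(C)C)[C@H](C(=O)O[Si](C)(C)C)CC/C=C(\C)C(=O)OCc2ccccc2 | intermediate
15 | (2R,5E)-7-(benzyloxy)-6-methyl-2-[(3E,5S)-4-methyl-7-[2-(propan-2-yl)-1,3-dioxolan-2-yl]-1-(trimethylsilyl)hept-3-en-1-yn-5-yl]-7-oxohept-5-enoic acid | CC(C)C1(OCCO1)CC[C@H](/C(C)=C/C#C[Si](C)(C)C)[C@H](C(=O)O)CC/C=C(\C)C(=O)OCc2ccccc2 | intermediate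
16 | 1-benzyl 7-methyl (2E,6R)-2-methyl-6-[(3E,5S)-4-methyl-7-[2-(propan-2-yl)-1,3-dioxolan-2-yl]-1-(trimethylsilyl)hept-3-en-1-yn-5-yl]hept-2-enedioate | CC(C)C1(OCCO1)CC[C@H](/C(C)=C/C#C[Si](C)(C)C)[C@H](C(=O)OC)CC/C=C(\C)C(=O)OCc2ccccc2 | intermediate
17 | 1-benzyl 7-methyl (2E,6R)-2-methyl-6-[(3E,5S)-4-methyl-7-[2-(propan-2-yl)-1,3-dioxolan-2-yl]hept-3-en-1-yn-5-yl]hept-2-enedioate | CC(C)C1(OCCO1)CC[C@H](/C(C)=C/C#C)[C@H](C(=O)OC)CC/C=C(\C)C(=O)OCc2ccccc2 | intermediate
18 | 1-benzyl 7-methyl (2E,6R)-2-methyl-6-[(3E,5S)-4-methyl-7-[2-(propan-2-yl)-1,3-dioxolan-2-yl]hepta-1,3-dien-5-yl]hept-2-enedioate | CC(C)C1(OCCO1)CC[C@H](/C(C)=C/C=C)[C@H](C(=O)OC)CC/C=C(\C)C(=O)OCc2ccccc2 | intermediate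
19 | 1-benzyl 6-methyl (1R,4aR,5S,6R,8aR)-1,4a-dimethyl-5-{2-[2-(propan-2-yl)-1,3-dioxolan-2-yl]ethyl}-1,2,4a,5,6,7,8,8a-octahydronaphthalene-1,6-dicarboxylate | CC(C)C1(OCCO1)CC[C@H]2[C@H](C(=O)OC)CC[C@@H]3[C@]2(C)C=CC[C@@]3(C)C(=O)OCc4ccccc4 | intermediate
20 | (1R,4aR,5S,6R,8aR)-6-(methoxycarbonyl)-1,4a-dimethyl-5-{2-[2-(propan-2-yl)-1,3-dioxolan-2-yl]ethyl}decahydronaphthalene-1-carboxylic acid | CC(C)C1(OCCO1)CC[C@H]2[C@H](C(=O)OC)CC[C@@H]3[C@]2(C)CCC[C@@]3(C)C(=O)O | intermediate
21 | (1R,4aS,5R,6R,8aR)-6-(methoxycarbonyl)-1,4a-dimethyl-6-(phenylselanyl)-5-{2-[2-(propan-2-yl)-1,3-dioxolan-2-yl]ethyl}decahydronaphthalene-1-carboxylic acid | CC(C)C1(OCCO1)CC[C@H]2[C@](C(=O)OC)([Se]c4ccccc4)CC[C@@H]3[C@]2(C)CCC[C@@]3(C)C(=O)O | intermediate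
22 | selenium oxide of 21 (6-benzeneseleninyl analogue; selenium centre unassigned) | CC(C)C1(OCCO1)CC[C@H]2[C@](C(=O)OC)([Se](=O)c4ccccc4)CC[C@@H]3[C@]2(C)CCC[C@@]3(C)C(=O)O | intermediate
23 | (1R,4aS,5R,8aR)-6-(methoxycarbonyl)-1,4a-dimethyl-5-{2-[2-(propan-2-yl)-1,3-dioxolan-2-yl]ethyl}-1,2,3,4,4a,5,8,8a-octahydronaphthalene-1-carboxylic acid | CC(C)C1(OCCO1)CC[C@H]2C(C(=O)OC)=CC[C@@H]3[C@]2(C)CCC[C@@]3(C)C(=O)O | intermediate
24 | (1R,4aS,5R,8aR)-1,4a-dimethyl-5-{2-[2-(propan-2-yl)-1,3-dioxolan-2-yl]ethyl}-1,2,3,4,4a,5,8,8a-octahydronaphthalene-1,6-dicarboxylic acid | CC(C)C1(OCCO1)CC[C@H]2C(C(=O)O)=CC[C@@H]3[C@]2(C)CCC[C@@]3(C)C(=O)O | intermediate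
25 | (1R,4aS,5R,8aR)-1,4a-dimethyl-5-(4-methyl-3-oxopentyl)-1,2,3,4,4a,5,8,8a-octahydronaphthalene-1,6-dicarboxylic acid | CC(C)C(=O)CC[C@H]1C(C(=O)O)=CC[C@@H]2[C@]1(C)CCC[C@@]2(C)C(=O)O | target

**Total step count:** 13. **Longest linear sequence:** 12 steps (steps 1–4 and 6–13; step 5 is a one-step branch).

**Steps most likely to fail**

1. Step 10. At the temperature the uncatalysed cycloaddition needs, the cis-methyl on the diene terminus keeps the diene out of the s-cis form and can lose hydrogen by a 1,5-shift, and the endo preference of the ester may be too small, so that cis-fused adduct forms alongside. The fallback replaces heat by a Lewis-acid-complexed dienophile at low temperature and sets out from 18. Mild aqueous acid (PPTS, acetone/H2O) first removes the dioxolane, which would not survive the aluminium reagent, to give keto triene F1. Me2AlCl (3 equiv) in CH2Cl2 at −20 °C should then give keto cycloadduct F2 through the ester-endo transition state. Re-ketalisation (ethane-1,2-diol, TsOH, benzene) comes back to the route at 19.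

2. Step 12. Enolisation of the hindered tertiary C8–H may be incomplete, or the selenoxide may eliminate toward C9 and give the tetrasubstituted isomer. The fallback is a palladium-mediated dehydrosilylation of Saegusa–Ito type, in which β-hydride elimination takes the accessible C7–H, and it sets out from 20. LiN(iPr)2 (2.4 equiv) followed by Me3SiCl should give silyl ketene acetal silyl ester F3. Pd(OAc)2 (1.1 equiv) in MeCN at rt and aqueous work-up come back to the route at 23.

3. Step 7. Enolisation may lose site selectivity (γ-deprotonation of the enoate arm, attack on the benzyl ester), and the sigmatropic shift may leak through the alkynyl arm. The fallback runs an orthoester Claisen rearrangement first and attaches the dienophile arm afterwards, and it sets out from 8. MeC(OMe)3 with catalytic propionic acid at 130 °C (Johnson–Claisen) should give heptenynoate ester F4 with the same C9 configuration. Its lithium enolate (LiN(iPr)2, THF/DMPU, −78 °C) is alkylated with bromo enoate F5, made by cross-metathesis of 4-bromobut-1-ene with 10. This comes back to the route at 16, as a mixture at C8 that converges at 23.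

**Further compounds**

F1 | step 10 | 1-benzyl 7-methyl (2E,6R)-6-[(3E,5S)-4,9-dimethyl-8-oxodeca-1,3-dien-5-yl]-2-methylhept-2-enedioate | CC(C)C(=O)CC[C@H](/C(C)=C/C=C)[C@H](C(=O)OC)CC/C=C(\C)C(=O)OCc1ccccc1
F2 | step 10 | 1-benzyl 6-methyl (1R,4aR,5S,6R,8aR)-1,4a-dimethyl-5-(4-methyl-3-oxopentyl)-1,2,4a,5,6,7,8,8a-octahydronaphthalene-1,6-dicarboxylate | CC(C)C(=O)CC[C@H]1[C@H](C(=O)OC)CC[C@@H]2[C@]1(C)C=CC[C@@]2(C)C(=O)OCc3ccccc3
F3 | step 12 | trimethylsilyl (1R,4aR,5R,8aR)-6-[methoxy(trimethylsilyloxy)methylidene]-1,4a-dimethyl-5-{2-[2-(propan-2-yl)-1,3-dioxolan-2-yl]ethyl}decahydronaphthalene-1-carboxylate | CC(C)C1(OCCO1)CC[C@H]2C(=C(OC)O[Si](C)(C)C)CC[C@@H]3[C@]2(C)CCC[C@@]3(C)C(=O)O[Si](C)(C)C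
F4 | step 7 | methyl (3S,4E)-4-methyl-3-{2-[2-(propan-2-yl)-1,3-dioxolan-2-yl]ethyl}-7-(trimethylsilyl)hept-4-en-6-ynoate | CC(C)C1(OCCO1)CC[C@H](/C(C)=C/C#C[Si](C)(C)C)CC(=O)OC
F5 | step 7 | benzyl (2E)-5-bromo-2-methylpent-2-enoate | BrCC/C=C(\C)C(=O)OCc1ccccc1
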